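**Retrosynthetic overview** (chain numbered C1, the alkyne CH, to C15, the ethyl CH3; O7 is the ring oxygen, O9 a sacrificial oxygen on C9)
1. Endgame: the C12 bromide comes from the 12R alcohol by SN2 inversion. The C6 acetate and the E-enyne (C1–C4) come from opening a C5–C6 oxirane at C5 with an (E)-enynylmagnesium reagent.
2. The C13 ethyl group and O12 both go back to the eight-membered lactone 7 (C13 = lactone C=O). They are installed by enolate hydroxylation at C12, ethylidenation of C13=O and ionic hydrogenation.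
3. Enabling feature: in the oxocene ring (O7, C7–C13) the Z C9=C10 double bond lies gamma,delta to C13, the carbon bound to the ring oxygen. With C13 raised to the lactone level, O=C13–C12–C11–C10=C9 is a Claisen retron.
4. The C11–C12 bond is therefore made by the [3,3] shift of the 2-methylene-4-vinyl-1,3-dioxane 6 (ring O7–C13–O9–C9–C8–C7). Compound 6 forms in the flask from the cyclic carbonate 5 and Cp2TiMe2, which supplies C12.
5. Order of rings: dioxolane (chiral pool, C5–C7), then 1,3-dioxan-2-one, then oxocinone (six to eight), then oxocene. Late in the route the dioxolane becomes an oxirane and is opened.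

Key step: step 5

Assumption: C9 in 4, 5 and 6 forms as a mixture of epimers and is written without a stereo mark, because step 5 erases this centre and both epimers should converge on 7.

**Step 1**
Reactants: 1 (R)-2,2-dimethyl-1,3-dioxolane-4-carbaldehyde
Product: 2 (1R)-1-[(4R)-2,2-dimethyl-1,3-dioxolan-4-yl]but-3-en-1-ol
Conditions: (+)-Ipc2B(allyl) (from (−)-alpha-pinene), Et2O, −78 °C; NaOH, H2O2, 0 to 25 °C
Reagents that add atoms: (+)-B-allyldiisopinocampheylborane, C=CCB(C1CC2CC(C1C)C2(C)C)C1CC2CC(C1C)C2(C)C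
Why: Brown asymmetric allylboration through a closed chair transition state, in which the isopinocampheyl ligands (reagent control) should override the Felkin bias of 1 and set C7 as R, syn to the C6 oxygen.

**Step 2**
Reactants: 2 (1R)-1-[(4R)-2,2-dimethyl-1,3-dioxolan-4-yl]but-3-en-1-ol
Product: 3 (3R)-3-[(4R)-2,2-dimethyl-1,3-dioxolan-4-yl]-3-hydroxypropanal
Conditions: O3, CH2Cl2, −78 °C; Me2S, −78 to 25 °C (used crude)
Reagents that add atoms: ozone, [O-][O+]=O
Why: Ozonolysis with reductive work-up cleaves the only C=C bond to the C9 aldehyde under neutral conditions, so the C6 and C7 stereocentres and the acetonide are not touched.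

**Step 3**
Reactants: 3 (3R)-3-[(4R)-2,2-dimethyl-1,3-dioxolan-4-yl]-3-hydroxypropanal
Product: 4 (1R,3RS)-1-[(4R)-2,2-dimethyl-1,3-dioxolan-4-yl]pent-4-ene-1,3-diol
Conditions: CH2=CHMgBr (3 equiv), THF, −78 to 0 °C; aq NH4Cl
Reagents that add atoms: vinylmagnesium bromide, C=C[Mg]Br
Why: Grignard 1,2-addition (the first equivalent only deprotonates O7–H) installs C10=C11 and O9, and the new C9 carbinol centre needs no control because step 5 erases it.

**Step 4**
Reactants: 4 (1R,3RS)-1-[(4R)-2,2-dimethyl-1,3-dioxolan-4-yl]pent-4-ene-1,3-diol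
Product: 5 (4R,6RS)-4-[(4R)-2,2-dimethyl-1,3-dioxolan-4-yl]-6-ethenyl-1,3-dioxan-2-one
Conditions: 1,1'-carbonyldiimidazole, toluene, 60 °C
Reagents that add atoms: 1,1'-carbonyldiimidazole, O=C(n1ccnc1)n1ccnc1
Why: Double acyl transfer from the reagent (cyclic carbonate formation from a 1,3-diol) ties O7 and O9 into the six-membered ring, brings in C13 and creates no stereocentre.

**Step 5**
Reactants: 5 (4R,6RS)-4-[(4R)-2,2-dimethyl-1,3-dioxolan-4-yl]-6-ethenyl-1,3-dioxan-2-one
Product: 7 (5Z,8R)-8-[(4R)-2,2-dimethyl-1,3-dioxolan-4-yl]-3,4,7,8-tetrahydro-2H-oxocin-2-one, via ketene acetal 6 (not isolated)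
Conditions: Cp2TiMe2 (1.3 equiv), toluene, 105 °C, dark
Reagents that add atoms: dimethyltitanocene, C[Ti](C)(C1C=CC=C1)C1C=CC=C1
Why: Thermolysis of Cp2TiMe2 releases Cp2Ti=CH2, which methylenates the carbonate C=O (Petasis methylenation) to the allyl ketene acetal 6 (C12=C13–O9–C9–C10=C11), and at the same temperature 6 undergoes a Claisen [3,3] shift that forms C11–C12, breaks C9–O9 and turns O9 into the lactone carbonyl oxygen. The closest known reaction type is the tandem methylenation/Claisen ring expansion of vinyl-substituted cyclic carbonates, and of ketene acetals made by selenoxide elimination, to medium-ring lactones. The eight-membered ring is closed as a six-to-eight ring enlargement through a bicyclo[3.3.1]-like transition state in which the pericyclic chair shares C13–O9–C9 with the dioxane ring. No new stereocentre is formed; the only new stereo-element, the C9=C10 geometry, is fixed as Z because the dioxane holds C8 axial on the pericyclic chair, C7 is not touched, and both C9 epimers should converge (anti through a chair dioxane with the C7 group equatorial, syn through a boat dioxane). The step needs methylenation of the carbonate without methylenation of the lactone formed, which the limited amount of reagent should secure, while the acetonide is inert and formation of the C=O bond makes the shift irreversible despite the ring strain.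

**Step 6**
Reactants: 7 (5Z,8R)-8-[(4R)-2,2-dimethyl-1,3-dioxolan-4-yl]-3,4,7,8-tetrahydro-2H-oxocin-2-one
Product: 9 (3R,5Z,8R)-8-[(4R)-2,2-dimethyl-1,3-dioxolan-4-yl]-3-hydroxy-3,4,7,8-tetrahydro-2H-oxocin-2-one, via potassium enolate 8 (not isolated)
Conditions: KN(SiMe3)2, THF, −78 °C; 2-(phenylsulfonyl)-3-phenyloxaziridine, −78 °C; AcOH
Reagents that add atoms: 2-(phenylsulfonyl)-3-phenyloxaziridine, O=S(=O)(c1ccccc1)N1OC1c1ccccc1
Why: Davis oxidation of the lactone enolate 8, in which the oxaziridine should reach C12 only from the outer face of the folded eight-membered enolate (peripheral attack, the inner face being covered by C8–C10 across the ring), placing O12 cis to the C7 substituent and setting C12 as R.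

**Step 7**
Reactants: 9 (3R,5Z,8R)-8-[(4R)-2,2-dimethyl-1,3-dioxolan-4-yl]-3-hydroxy-3,4,7,8-tetrahydro-2H-oxocin-2-one
Product: 10 (3R,5Z,8R)-3-(tert-butyldimethylsilyloxy)-8-[(4R)-2,2-dimethyl-1,3-dioxolan-4-yl]-3,4,7,8-tetrahydro-2H-oxocin-2-one
Conditions: TBSOTf, 2,6-lutidine, CH2Cl2, 0 °C
Reagents that add atoms: tert-butyldimethylsilyl triflate, CC(C)(C)[Si](C)(C)OS(=O)(=O)C(F)(F)F
Why: Silyl ether formation with a hindered, weak base protects O12 without epimerising the acidic C12 position.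

**Step 8**
Reactants: 10 (3R,5Z,8R)-3-(tert-butyldimethylsilyloxy)-8-[(4R)-2,2-dimethyl-1,3-dioxolan-4-yl]-3,4,7,8-tetrahydro-2H-oxocin-2-one
Product: 11 (2Z,3R,5Z,8R)-3-(tert-butyldimethylsilyloxy)-8-[(4R)-2,2-dimethyl-1,3-dioxolan-4-yl]-2-ethylidene-3,4,7,8-tetrahydro-2H-oxocine
Conditions: CH3CHBr2, TiCl4, Zn, TMEDA, PbCl2 (cat.), THF, 25 °C
Reagents that add atoms: 1,1-dibromoethane, CC(Br)Br
Why: Takai–Utimoto alkylidenation of the lactone carbonyl delivers C14 and C15 without opening the ring; the reagent is non-basic, so C12 is safe, and the enol ether geometry (Z expected) is of no consequence.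

**Step 9**
Reactants: 11 (2Z,3R,5Z,8R)-3-(tert-butyldimethylsilyloxy)-8-[(4R)-2,2-dimethyl-1,3-dioxolan-4-yl]-2-ethylidene-3,4,7,8-tetrahydro-2H-oxocine
Product: 13 (2R,3R,5Z,8R)-3-(tert-butyldimethylsilyloxy)-8-[(4R)-2,2-dimethyl-1,3-dioxolan-4-yl]-2-ethyl-3,4,7,8-tetrahydro-2H-oxocine, via oxocarbenium trifluoroacetate 12 (not isolated)
Conditions: Et3SiH, CF3CO2H, CH2Cl2, −78 °C
Reagents that add atoms: none
Why: Ionic hydrogenation, in which only the electron-rich enol ether is protonated (at C14) to 12 and Et3SiH should deliver hydride to C13 from the face opposite to the C12 silyloxy group and the C7 substituent, setting C13 as R (2,8-cis) and leaving C9=C10 untouched.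

**Step 10**
Reactants: 13 (2R,3R,5Z,8R)-3-(tert-butyldimethylsilyloxy)-8-[(4R)-2,2-dimethyl-1,3-dioxolan-4-yl]-2-ethyl-3,4,7,8-tetrahydro-2H-oxocine
Product: 14 (1R)-1-[(2R,4Z,7R,8R)-7-(tert-butyldimethylsilyloxy)-8-ethyl-3,6,7,8-tetrahydro-2H-oxocin-2-yl]ethane-1,2-diol
Conditions: AcOH–H2O (4:1), 40 °C
Reagents that add atoms: none
Why: Mild acid hydrolysis of the terminal acetonide, which the secondary TBS ether and the ring ether should survive.

**Step 11**
Reactants: 14 (1R)-1-[(2R,4Z,7R,8R)-7-(tert-butyldimethylsilyloxy)-8-ethyl-3,6,7,8-tetrahydro-2H-oxocin-2-yl]ethane-1,2-diol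
Product: 16 tert-butyl{[(2R,3R,5Z,8R)-2-ethyl-8-[(2R)-oxiran-2-yl]-3,4,7,8-tetrahydro-2H-oxocin-3-yl]oxy}dimethylsilane, via sodium alkoxide monotosylate 15 (not isolated)
Conditions: NaH, N-tosylimidazole, THF, 0 to 25 °C
Reagents that add atoms: none
Why: One-pot diol-to-epoxide conversion, in which the primary alkoxide is sulfonylated selectively to 15 and the C6 alkoxide closes the oxirane by intramolecular Williamson displacement at C5, so C6 keeps its R configuration.

**Step 12**
Reactants: 17 1,4-bis(trimethylsilyl)buta-1,3-diyne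
Product: 18 buta-1,3-diyn-1-yl(trimethyl)silane
Conditions: MeLi·LiBr (1 equiv), Et2O, 0 to 25 °C; aq NH4Cl
Reagents that add atoms: none
Why: Nucleophilic cleavage of one C–Si bond of the symmetrical diyne by one equivalent of MeLi (selective monodesilylation), followed by protonation on work-up, frees one terminal alkyne.

**Step 13**
Reactants: 18 buta-1,3-diyn-1-yl(trimethyl)silane
Product: 20 [(3E)-4-iodobut-3-en-1-yn-1-yl](trimethyl)silane, via alkenylzirconocene chloride 19 (not isolated)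
Conditions: Cp2Zr(H)Cl, THF, 25 °C; I2, 0 °C
Reagents that add atoms: iodine, II
Why: Hydrozirconation adds Zr–H syn, with zirconium at the terminal carbon of the free alkyne, to give 19, and iodinolysis with retention gives the E-iodide.

**Step 14**
Reactants: 20 [(3E)-4-iodobut-3-en-1-yn-1-yl](trimethyl)silane; 16 tert-butyl{[(2R,3R,5Z,8R)-2-ethyl-8-[(2R)-oxiran-2-yl]-3,4,7,8-tetrahydro-2H-oxocin-3-yl]oxy}dimethylsilane
Product: 22 (1R,3E)-1-[(2R,4Z,7R,8R)-7-(tert-butyldimethylsilyloxy)-8-ethyl-3,6,7,8-tetrahydro-2H-oxocin-2-yl]-6-(trimethylsilyl)hex-3-en-5-yn-1-ol, via alkenylmagnesium chloride 21 (not isolated)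
Conditions: 20, i-PrMgCl·LiCl, THF, −20 °C; CuI (10 mol %), then 16, −20 to 0 °C; aq NH4Cl
Reagents that add atoms: none
Why: Iodine–magnesium exchange with retention of the E geometry gives 21, whose CuI-catalysed SN2 opening of the terminal epoxide at C5 forms C4–C5 and frees the C6 alcohol without touching the C6 stereocentre.

**Step 15**
Reactants: 22 (1R,3E)-1-[(2R,4Z,7R,8R)-7-(tert-butyldimethylsilyloxy)-8-ethyl-3,6,7,8-tetrahydro-2H-oxocin-2-yl]-6-(trimethylsilyl)hex-3-en-5-yn-1-ol
Product: 23 (1R,3E)-1-[(2R,4Z,7R,8R)-7-(tert-butyldimethylsilyloxy)-8-ethyl-3,6,7,8-tetrahydro-2H-oxocin-2-yl]-6-(trimethylsilyl)hex-3-en-5-yn-1-yl acetate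
Conditions: Ac2O, pyridine, DMAP (cat.), CH2Cl2, 25 °C
Reagents that add atoms: acetic anhydride, CC(=O)OC(C)=O
Why: DMAP-catalysed acetylation of the only free hydroxyl group.

**Step 16**
Reactants: 23 (1R,3E)-1-[(2R,4Z,7R,8R)-7-(tert-butyldimethylsilyloxy)-8-ethyl-3,6,7,8-tetrahydro-2H-oxocin-2-yl]-6-(trimethylsilyl)hex-3-en-5-yn-1-yl acetate
Product: 24 (1R,3E)-1-[(2R,4Z,7R,8R)-8-ethyl-7-hydroxy-3,6,7,8-tetrahydro-2H-oxocin-2-yl]hex-3-en-5-yn-1-yl acetate
Conditions: Bu4NF, AcOH, THF, 0 to 25 °C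
Reagents that add atoms: none
Why: Fluoride-induced cleavage of both the O–Si and the alkynyl C–Si bond, buffered by AcOH so that the acetate is neither cleaved nor shifted.

**Step 17**
Reactants: 24 (1R,3E)-1-[(2R,4Z,7R,8R)-8-ethyl-7-hydroxy-3,6,7,8-tetrahydro-2H-oxocin-2-yl]hex-3-en-5-yn-1-yl acetate
Product: 25 (1R,3E)-1-[(2R,4Z,7S,8R)-7-bromo-8-ethyl-3,6,7,8-tetrahydro-2H-oxocin-2-yl]hex-3-en-5-yn-1-yl acetate
Conditions: CBr4, P(n-C8H17)3, toluene, 70 °C
Reagents that add atoms: carbon tetrabromide, BrC(Br)(Br)Br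
Why: Appel-type bromination, in which O12 is activated by the CBr4/phosphine pair and displaced by bromide in an SN2 reaction with inversion, turning 12R-OH into 12S-Br, trans to the ethyl group.

**Compound list**
1 | (R)-2,2-dimethyl-1,3-dioxolane-4-carbaldehyde | O=C[C@H]1COC(C)(C)O1 | starting material
2 | (1R)-1-[(4R)-2,2-dimethyl-1,3-dioxolan-4-yl]but-3-en-1-ol | C=CC[C@@H](O)[C@H]1COC(C)(C)O1 | intermediate
3 | (3R)-3-[(4R)-2,2-dimethyl-1,3-dioxolan-4-yl]-3-hydroxypropanal | O=CC[C@@H](O)[C@H]1COC(C)(C)O1 | intermediate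
4 | (1R,3RS)-1-[(4R)-2,2-dimethyl-1,3-dioxolan-4-yl]pent-4-ene-1,3-diol (C9 epimers) | C=CC(O)C[C@@H](O)[C@H]1COC(C)(C)O1 | intermediate
5 | (4R,6RS)-4-[(4R)-2,2-dimethyl-1,3-dioxolan-4-yl]-6-ethenyl-1,3-dioxan-2-one (C9 epimers) | C=CC1C[C@@H](OC(=O)O1)[C@H]2COC(C)(C)O2 | intermediate
6 | (4R,6RS)-4-[(4R)-2,2-dimethyl-1,3-dioxolan-4-yl]-6-ethenyl-2-methylidene-1,3-dioxane (ketene acetal, not isolated) | C=CC1C[C@@H](OC(=C)O1)[C@H]2COC(C)(C)O2 | intermediate
7 | (5Z,8R)-8-[(4R)-2,2-dimethyl-1,3-dioxolan-4-yl]-3,4,7,8-tetrahydro-2H-oxocin-2-one | O=C1CC/C=C\C[C@@H](O1)[C@H]2COC(C)(C)O2 | intermediate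
8 | potassium enolate of 7 (not isolated) | [K+].[O-]/C1=C/C/C=C\C[C@@H](O1)[C@H]2COC(C)(C)O2 | intermediate
9 | (3R,5Z,8R)-3-hydroxy lactone | O=C1[C@H](O)C/C=C\C[C@@H](O1)[C@H]2COC(C)(C)O2 | intermediate
10 | (3R,5Z,8R)-3-(tert-butyldimethylsilyloxy) lactone | O=C1[C@H](O[Si](C)(C)C(C)(C)C)C/C=C\C[C@@H](O1)[C@H]2COC(C)(C)O2 | intermediate
11 | (2Z,3R,5Z,8R)-2-ethylidene enol ether | C/C=C1/[C@H](O[Si](C)(C)C(C)(C)C)C/C=C\C[C@@H](O1)[C@H]2COC(C)(C)O2 | intermediate
12 | C13 oxocarbenium trifluoroacetate (not isolated) | CCC1=[O+][C@H](C/C=C\C[C@H]1O[Si](C)(C)C(C)(C)C)[C@H]2COC(C)(C)O2.[O-]C(=O)C(F)(F)F | intermediate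
13 | (2R,3R,5Z,8R)-3-(tert-butyldimethylsilyloxy)-8-[(4R)-2,2-dimethyl-1,3-dioxolan-4-yl]-2-ethyl-3,4,7,8-tetrahydro-2H-oxocine | CC1(C)OC[C@@H](O1)[C@H]2C/C=C\C[C@@H](O[Si](C)(C)C(C)(C)C)[C@@H](CC)O2 | intermediate
14 | (1R)-1-[(2R,4Z,7R,8R)-7-(tert-butyldimethylsilyloxy)-8-ethyl-3,6,7,8-tetrahydro-2H-oxocin-2-yl]ethane-1,2-diol | OC[C@@H](O)[C@H]1C/C=C\C[C@@H](O[Si](C)(C)C(C)(C)C)[C@@H](CC)O1 | intermediate
15 | sodium C6 alkoxide of the C5 monotosylate of 14 (not isolated) | Cc1ccc(cc1)S(=O)(=O)OC[C@@H]([O-])[C@H]1C/C=C\C[C@@H](O[Si](C)(C)C(C)(C)C)[C@@H](CC)O1.[Na+] | intermediate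
16 | (2R)-oxiranyl oxocene TBS ether | C1O[C@H]1[C@H]2C/C=C\C[C@@H](O[Si](C)(C)C(C)(C)C)[C@@H](CC)O2 | intermediate
17 | 1,4-bis(trimethylsilyl)buta-1,3-diyne | C[Si](C)(C)C#CC#C[Si](C)(C)C | starting material
18 | buta-1,3-diyn-1-yl(trimethyl)silane | C[Si](C)(C)C#CC#C | intermediate
19 | (E)-alkenylzirconocene chloride (not isolated) | C[Si](C)(C)C#C/C=C/[Zr](Cl)(C1C=CC=C1)C1C=CC=C1 | intermediate
20 | [(3E)-4-iodobut-3-en-1-yn-1-yl](trimethyl)silane | C[Si](C)(C)C#C/C=C/I | intermediate
21 | (E)-alkenylmagnesium chloride (not isolated) | C[Si](C)(C)C#C/C=C/[Mg]Cl | intermediate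
22 | C6 alcohol carrying the TMS-enyne and the C12 TBS ether | C[Si](C)(C)C#C/C=C/C[C@@H](O)[C@H]1C/C=C\C[C@@H](O[Si](C)(C)C(C)(C)C)[C@@H](CC)O1 | intermediate
23 | C6 acetate of 22 | C[Si](C)(C)C#C/C=C/C[C@@H](OC(C)=O)[C@H]1C/C=C\C[C@@H](O[Si](C)(C)C(C)(C)C)[C@@H](CC)O1 | intermediate
24 | (12R)-hydroxy enyne acetate | C#C/C=C/C[C@@H](OC(C)=O)[C@H]1C/C=C\C[C@@H](O)[C@@H](CC)O1 | intermediate
25 | (1R,3E)-1-[(2R,4Z,7S,8R)-7-bromo-8-ethyl-3,6,7,8-tetrahydro-2H-oxocin-2-yl]hex-3-en-5-yn-1-yl acetate | C#C/C=C/C[C@@H](OC(C)=O)[C@H]1C/C=C\C[C@H](Br)[C@@H](CC)O1 | target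

**Step count**
Total steps: 17. Fifteen are in the main line and two make iodide 20. The longest linear sequence is 15 steps (steps 1–11 and 14–17).

**Steps most likely to fail**

Step 8. Ethylidene transfer to the hindered carbonyl next to the silyloxy group may stall, or the titanium alkylidene may engage the ring alkene. The fallback sets out from 10.
- Thionation with Lawesson's reagent (toluene, 110 °C) gives the thionolactone F1.
- Carbophilic addition of EtLi to the C=S bond at −78 °C, followed by S-methylation with MeI, gives the mixed S-methyl thioketal F2 with the ring intact.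
- Homolytic desulfurisation with Ph3SnH/AIBN transfers hydrogen to the C13 radical from the less hindered face.
- This comes back to the route at 13 and bypasses steps 8 and 9.

Step 6. Facial selectivity in the enolate oxidation may be poor or reversed, and this would also mislead the hydride delivery of step 9.

Step 17. Bromide substitution at the hindered homoallylic C12 position may be slow. Participation of the ring oxygen or of the C9=C10 alkene, or elimination, may then compete. The fallback sets out from 24.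
- Sulfonylation with ClCH2SO2Cl/pyridine gives the chloromethanesulfonate F3, a small and very reactive leaving group.
- F3 is displaced in a separate SN2 step by LiBr in DMF at 25 °C with inversion.
- This comes back to the route at 25.

**Further compounds**
F1 | step 8 | (3R,5Z,8R)-3-(tert-butyldimethylsilyloxy)-8-[(4R)-2,2-dimethyl-1,3-dioxolan-4-yl]-3,4,7,8-tetrahydro-2H-oxocine-2-thione | S=C1[C@H](O[Si](C)(C)C(C)(C)C)C/C=C\C[C@@H](O1)[C@H]2COC(C)(C)O2
F2 | step 8 | 2-ethyl-2-(methylsulfanyl) mixed thioketal (C13 epimers) | CC1(C)OC[C@@H](O1)[C@H]2C/C=C\C[C@@H](O[Si](C)(C)C(C)(C)C)C(CC)(SC)O2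
F3 | step 17 | C12 chloromethanesulfonate of 24 | C#C/C=C/C[C@@H](OC(C)=O)[C@H]1C/C=C\C[C@@H](OS(=O)(=O)CCl)[C@@H](CC)O1
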